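**Plan**
1. Retrosynthesis: the C17 methyl and the free C6 acid come last (from a C16=C17 methylene ketone benzyl ester). The C12–C16 bond is then re-formed to a cyclopropyl ketone, whose C16–C13 and C16–C12 bonds are cut together to a C8 diazoacetyl group and a C12=C13 alkene.
2. Enabling feature: ring D (C8, C15, C16, C13, C14) carries its ketone bridge C15–C16 between C8 and C13, which are 1,3-related in ring C (C8, C9, C11, C12, C13, C14). A carbene at C16 on a C8 acyl arm therefore sits over the C12=C13 bond; the step builds 2 rings, 2 skeletal bonds and 3 stereocentres.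
3. Earlier cuts: C8–C14 and C9–C11 (Diels–Alder, butadiene), C8=C9 with the C20–O–C7 ester (acetoacetate Knoevenagel lactone), C10–C9 and C10–C20 (two enolate alkylations), C5–C6 (conjugate vinylation).
4. Forward order: ring A from 4,4-dimethylcyclohexenone (steps 1–11), spiro δ-lactone (12), ring C (13), cyclopropane and ring D together (15), then ring opening, C17 and deprotection (16–18).
5. Stereochemistry: C5 by Rh/(R)-BINAP desymmetrisation of a dienone; C10 by two alkylations anti to the C5 ester; C1 by hydroxyl-directed reduction; C8 and C9 by cycloaddition on the C1 face of the lactone; C12, C13, C16 by the tether; C16 finally by exo-face hydrogenation.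

Key step: step 15

**Remarks**
- Atom numbers are those of the target: ring A = C1–C5, C10 (C4 gem-dimethyl); C6 = carboxyl carbon on C5; C20 = CH2O on C10; C7 = lactone carbonyl; ring C = C8, C9, C11–C14; C15 = ketone; C16, C17 = its α-carbon and methyl.
- In the target the C1 oxygen, C6 and C20 lie on one face of ring A and C9 on the other.
- 4-Methoxybenzyl chloromethyl ether is assumed to be purchasable; formaldehyde is used as the dry monomer gas from cracking paraformaldehyde in a side flask.
- The (R)-ligand in step 2 is assigned by analogy with cyclohex-2-enone and would be confirmed on the product.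

**Route**

Step 1
Reactants: 1 4,4-dimethylcyclohex-2-en-1-one
Product: 2 4,4-dimethylcyclohexa-2,5-dien-1-one
Conditions: DDQ (1.3 equiv), 1,4-dioxane, reflux
Reagents that add atoms: none
Why: Quinone dehydrogenation of a 4,4-disubstituted cyclohexenone to the cross-conjugated dienone is standard, and it gives a symmetric substrate whose second enone later blocks enolisation on the C2 side.

Step 2
Reactants: 2 4,4-dimethylcyclohexa-2,5-dien-1-one; 3 potassium ethenyltrifluoroborate
Product: 4 (5R)-5-ethenyl-4,4-dimethylcyclohex-2-en-1-one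
Conditions: [RhCl(C2H4)2]2 (2.5 mol %), (R)-BINAP (5.5 mol %), dioxane/H2O (10:1), 80 °C
Reagents that add atoms: none
Why: In this Hayashi–Miyaura reaction the Rh–BINAP alkenyl species should add 1,4 to one of the two homotopic enone halves from one face, so the catalyst sets C5, and the more hindered mono-adduct should resist a second addition.

Step 3
Reactants: 4 (5R)-5-ethenyl-4,4-dimethylcyclohex-2-en-1-one
Product: 6 (1S)-2,2-dimethyl-5-oxocyclohex-3-ene-1-carboxylic acid, via keto aldehyde 5 (not isolated)
Conditions: O3, CH2Cl2, –78 °C (Sudan red 7B end point), then PPh3; then NaClO2, NaH2PO4, 2-methylbut-2-ene, t-BuOH/H2O, 0 °C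
Reagents that add atoms: ozone, [O-][O+]=O; sodium chlorite, [Na+].[O-]Cl=O
Why: Ozone should attack the electron-rich terminal alkene much faster than the electron-poor enone, and Pinnick oxidation of the aldehyde gives the C6 acid without touching the enone or C5.

Step 4
Reactants: 6 (1S)-2,2-dimethyl-5-oxocyclohex-3-ene-1-carboxylic acid
Product: 7 benzyl (1S)-2,2-dimethyl-5-oxocyclohex-3-ene-1-carboxylate
Conditions: BnBr, KHCO3, DMF, rt
Reagents that add atoms: benzyl bromide, BrCc1ccccc1
Why: SN2 O-alkylation of the carboxylate gives an ester that should survive all later steps and is removed in the final hydrogenation.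

Step 5
Reactants: 7 benzyl (1S)-2,2-dimethyl-5-oxocyclohex-3-ene-1-carboxylate; 8 4-methoxybenzyl chloromethyl ether
Product: 9 benzyl (1S,6R)-6-{[(4-methoxybenzyl)oxy]methyl}-2,2-dimethyl-5-oxocyclohex-3-ene-1-carboxylate
Conditions: LiN(i-Pr)2 (1.05 equiv), THF, –78 °C; then 8, –78 → –40 °C
Reagents that add atoms: none
Why: Kinetic deprotonation of the cyclohexenone can occur only at the α′ carbon C10 (C2 is vinylic), and enolate alkylation with the reactive α-chloro ether brings in C20; the C10 configuration formed here (mainly trans) is erased in step 6.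

Step 6
Reactants: 9 benzyl (1S,6R)-6-{[(4-methoxybenzyl)oxy]methyl}-2,2-dimethyl-5-oxocyclohex-3-ene-1-carboxylate; 10 formaldehyde
Product: 11 benzyl (1R,6R)-6-(hydroxymethyl)-6-{[(4-methoxybenzyl)oxy]methyl}-2,2-dimethyl-5-oxocyclohex-3-ene-1-carboxylate
Conditions: LiN(i-Pr)2 (1.1 equiv), THF, –78 °C; CH2O (g), –78 °C; NH4Cl (aq), –78 °C
Reagents that add atoms: none
Why: Re-enolisation at C10 and aldol addition to formaldehyde create the quaternary centre, the electrophile entering anti to the adjacent C5 ester so that the new CH2OH (C9) is trans and the CH2OPMB (C20) cis to C6; the cold quench guards against retro-aldol loss.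

Step 7
Reactants: 11 benzyl (1R,6R)-6-(hydroxymethyl)-6-{[(4-methoxybenzyl)oxy]methyl}-2,2-dimethyl-5-oxocyclohex-3-ene-1-carboxylate
Product: 12 benzyl (1R,2R)-2-(hydroxymethyl)-2-{[(4-methoxybenzyl)oxy]methyl}-6,6-dimethyl-3-oxocyclohexane-1-carboxylate
Conditions: H2 (1 atm), 10% Pd/C, Ph2S (1 mol %), EtOAc, rt
Reagents that add atoms: none
Why: Hydrogenation over sulfide-poisoned Pd/C saturates the C2=C3 enone alkene while the benzyl ester and the 4-methoxybenzyl ether, which need more active palladium for hydrogenolysis, should be kept.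

Step 8
Reactants: 12 benzyl (1R,2R)-2-(hydroxymethyl)-2-{[(4-methoxybenzyl)oxy]methyl}-6,6-dimethyl-3-oxocyclohexane-1-carboxylate
Product: 13 benzyl (1R,2R,3S)-3-hydroxy-2-(hydroxymethyl)-2-{[(4-methoxybenzyl)oxy]methyl}-6,6-dimethylcyclohexane-1-carboxylate
Conditions: Me4NBH(OAc)3 (5 equiv), MeCN/AcOH (1:1), –30 → 0 °C
Reagents that add atoms: none
Why: In this Evans–Saksena reduction the C9 hydroxyl binds boron and delivers hydride to the C1 carbonyl from its own face, so the new C1 oxygen ends anti to C9 and cis to C20 and C6, and the mild reagent leaves the ester alone.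

Step 9
Reactants: 13 benzyl (1R,2R,3S)-3-hydroxy-2-(hydroxymethyl)-2-{[(4-methoxybenzyl)oxy]methyl}-6,6-dimethylcyclohexane-1-carboxylate
Product: 14 benzyl (1R,2R,3S)-2-formyl-3-hydroxy-2-{[(4-methoxybenzyl)oxy]methyl}-6,6-dimethylcyclohexane-1-carboxylate
Conditions: TEMPO (10 mol %), PhI(OAc)2 (1.2 equiv), CH2Cl2, rt
Reagents that add atoms: none
Why: Oxoammonium (TEMPO) oxidation with PhI(OAc)2 is selective for primary over secondary alcohols and should stop at the C9 aldehyde.

Step 10
Reactants: 14 benzyl (1R,2R,3S)-2-formyl-3-hydroxy-2-{[(4-methoxybenzyl)oxy]methyl}-6,6-dimethylcyclohexane-1-carboxylate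
Product: 15 benzyl (1R,2R,3S)-3-acetoxy-2-formyl-2-{[(4-methoxybenzyl)oxy]methyl}-6,6-dimethylcyclohexane-1-carboxylate
Conditions: Ac2O, pyridine, DMAP (cat.), CH2Cl2, 0 °C → rt
Reagents that add atoms: acetic anhydride, CC(=O)OC(C)=O
Why: DMAP-catalysed acylation of the remaining secondary alcohol installs the C1 acetate of the target once all hydride steps are past.

Step 11
Reactants: 15 benzyl (1R,2R,3S)-3-acetoxy-2-formyl-2-{[(4-methoxybenzyl)oxy]methyl}-6,6-dimethylcyclohexane-1-carboxylate
Product: 16 benzyl (1R,2R,3S)-3-acetoxy-2-formyl-2-(hydroxymethyl)-6,6-dimethylcyclohexane-1-carboxylate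
Conditions: DDQ (1.3 equiv), CH2Cl2/pH 7 buffer (10:1), 0 °C → rt
Reagents that add atoms: none
Why: Oxidative cleavage of the electron-rich 4-methoxybenzyl ether by DDQ frees the C20 hydroxyl under neutral conditions that should spare benzyl ester, acetate and aldehyde.

Step 12
Reactants: 16 benzyl (1R,2R,3S)-3-acetoxy-2-formyl-2-(hydroxymethyl)-6,6-dimethylcyclohexane-1-carboxylate; 17 2,2,6-trimethyl-4H-1,3-dioxin-4-one
Product: 19 benzyl (6S,7R,11S)-11-acetoxy-4-acetyl-8,8-dimethyl-3-oxo-2-oxaspiro[5.5]undec-4-ene-7-carboxylate, via acetoacetate 18 (not isolated)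
Conditions: 17 (1.2 equiv), toluene, 110 °C; then piperidine (10 mol %), AcOH (10 mol %), 4 Å molecular sieves, 50 °C
Reagents that add atoms: none
Why: Thermal retro-[4+2] of 17 gives acetylketene, which acylates the C20 alcohol, and the acetoacetate then closes the six-membered lactone by intramolecular Knoevenagel condensation with the C9 aldehyde.

Step 13
Reactants: 19 benzyl (6S,7R,11S)-11-acetoxy-4-acetyl-8,8-dimethyl-3-oxo-2-oxaspiro[5.5]undec-4-ene-7-carboxylate; 20 buta-1,3-diene
Product: 21 C8-acetyl Diels–Alder adduct (cis-fused δ-lactone and ring C cyclohexene with C12=C13)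
Conditions: 20 (excess), ZnCl2 (1.5 equiv), Et2O/CH2Cl2, sealed tube, rt
Reagents that add atoms: none
Why: In this Lewis acid-promoted Diels–Alder reaction of a chelated 2-acyl enoate, suprafacial addition fixes the cis lactone–ring C fusion (C8, C9), and the diene should bond to C9 anti to the C10–C5 bond, on the face flanked by the small C1 acetoxy methine and away from C5 with its ester and neighbouring gem-dimethyl group.

Step 14
Reactants: 21 C8-acetyl Diels–Alder adduct
Product: 23 C8 diazoacetyl lactone (cyclohexenyl diazomethyl ketone), via trifluoroacetyl diketone 22 (not isolated)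
Conditions: LiN(SiMe3)2 (1.1 equiv), THF, –78 °C; CF3CO2CH2CF3 (1.2 equiv); HCl (aq) work-up; then MsN3 (1.5 equiv), Et3N, H2O (1 equiv), MeCN, rt
Reagents that add atoms: methanesulfonyl azide, CS(=O)(=O)N=[N+]=[N-]; 2,2,2-trifluoroethyl trifluoroacetate, O=C(OCC(F)(F)F)C(F)(F)F (its atoms stay only in 22)
Why: In this Regitz-type deacylative diazo transfer the methyl ketone, enolisable only at its CH3, is activated by Claisen trifluoroacetylation and the 1,3-diketone then takes the diazo group from the sulfonyl azide with loss of the trifluoroacetyl group.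

Step 15
Reactants: 23 C8 diazoacetyl lactone
Product: 24 cyclopropyl ketone (tricyclo[3.2.1.0^2,7]octan-6-one unit: C16 bonded to C12, C13 and C15)
Conditions: Rh2(OAc)4 (2 mol %), CH2Cl2, rt, slow addition of 23
Reagents that add atoms: none
Why: Rh2(OAc)4 expels N2 from 23 to give an electrophilic rhodium carbenoid at C16, which adds to C12=C13 in a concerted, asynchronous [2+1] step that forms C16–C13 and C16–C12. The closest known reaction type is the copper- or rhodium-catalysed intramolecular cyclopropanation of cyclohex-3-enyl diazomethyl ketones to tricyclo[3.2.1.0^2,7]octan-6-ones. The cyclopentanone ring (C8, C15, C16, C13, C14) closes in the exo sense across the three-atom link C15–C8–C14 (the bicyclo[3.1.0]hexan-2-one mode), and the cyclopropane (C12, C13, C16) closes by the cheletropic addition itself. C13 and C12 are set by delivery to the ring C face that carries the axial C8 acyl arm, hence by C8 from step 13, and C16 by the geometry of the fused tricycle, so only one diastereomer is possible. The step needs cyclopropanation to beat insertion into the allylic C11–H bond and ylide formation with the C7 lactone carbonyl; the conformer with the acyl arm axial holds C16 directly over the alkene, the alkene is the most nucleophilic site within reach, and ester-derived ylides form reversibly.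

Step 16
Reactants: 24 cyclopropyl ketone
Product: 25 bicyclo[3.2.1]octanone (C16H2 ketone, C12H2)
Conditions: SmI2 (2.2 equiv), t-BuOH (2 equiv), THF, –78 °C
Reagents that add atoms: none
Why: In this reductive cyclopropyl ketone opening, the ketyl formed by SmI2 (chelated by the lactone carbonyl) should fragment the C16–C12 bond, the cyclopropane bond best aligned with the ketyl π orbital and outside the five-membered ring, and the C12 radical and samarium enolate are then reduced and protonated, leaving C13 untouched.

Step 17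
Reactants: 25 bicyclo[3.2.1]octanone; 26 bis(dimethylamino)methane
Product: 28 16-methylene ketone, via Mannich base 27 (not isolated)
Conditions: 26 (excess), Ac2O, DMF, 95 °C
Reagents that add atoms: none
Why: Mannich reaction of the ketone, enolisable only at C16, with the iminium ion made from 26 and Ac2O, followed by β-elimination of dimethylamine in the same pot, is an established one-step α-methylenation of hindered bridged cyclopentanones.

Step 18
Reactants: 28 16-methylene ketone
Product: 29 target acid CNP0161834.1 (1S,5R,8S,9S,10S,13R,16R)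
Conditions: H2 (1 atm), 10% Pd/C, EtOAc, rt
Reagents that add atoms: none
Why: Heterogeneous hydrogenation should add H2 to the exocyclic enone from the exo face (the side of the one-carbon bridge C14), placing the C17 methyl endo as in the target, and the same catalyst hydrogenolyses the benzyl ester under neutral conditions that cannot epimerise C16.

**Compound list**
1 | 4,4-dimethylcyclohex-2-en-1-one | CC1(C)CCC(=O)C=C1 | starting material
2 | 4,4-dimethylcyclohexa-2,5-dien-1-one | CC1(C)C=CC(=O)C=C1 | intermediate
3 | potassium ethenyltrifluoroborate | C=C[B-](F)(F)F.[K+] | starting material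
4 | (5R)-5-ethenyl-4,4-dimethylcyclohex-2-en-1-one | O=C1C=CC(C)(C)[C@@H](C=C)C1 | intermediate
5 | (1S)-2,2-dimethyl-5-oxocyclohex-3-ene-1-carbaldehyde (keto aldehyde) | O=C1C=CC(C)(C)[C@@H](C=O)C1 | intermediate
6 | (1S)-2,2-dimethyl-5-oxocyclohex-3-ene-1-carboxylic acid | O=C1C=CC(C)(C)[C@@H](C(=O)O)C1 | intermediate
7 | benzyl (1S)-2,2-dimethyl-5-oxocyclohex-3-ene-1-carboxylate | O=C1C=CC(C)(C)[C@@H](C(=O)OCc2ccccc2)C1 | intermediate
8 | 4-methoxybenzyl chloromethyl ether, 1-[(chloromethoxy)methyl]-4-methoxybenzene | COc1ccc(COCCl)cc1 | starting material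
9 | benzyl (1S,6R)-6-{[(4-methoxybenzyl)oxy]methyl}-2,2-dimethyl-5-oxocyclohex-3-ene-1-carboxylate (ester and CH2OPMB trans) | O=C1C=CC(C)(C)[C@@H](C(=O)OCc2ccccc2)[C@@H]1COCc3ccc(OC)cc3 | intermediate
10 | formaldehyde | C=O | starting material
11 | benzyl (1R,6R)-6-(hydroxymethyl)-6-{[(4-methoxybenzyl)oxy]methyl}-2,2-dimethyl-5-oxocyclohex-3-ene-1-carboxylate (CH2OH trans, CH2OPMB cis to the ester) | O=C1C=CC(C)(C)[C@@H](C(=O)OCc2ccccc2)[C@@]1(CO)COCc3ccc(OC)cc3 | intermediate
12 | benzyl (1R,2R)-2-(hydroxymethyl)-2-{[(4-methoxybenzyl)oxy]methyl}-6,6-dimethyl-3-oxocyclohexane-1-carboxylate | O=C1CCC(C)(C)[C@@H](C(=O)OCc2ccccc2)[C@@]1(CO)COCc3ccc(OC)cc3 | intermediate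
13 | benzyl (1R,2R,3S)-3-hydroxy-2-(hydroxymethyl)-2-{[(4-methoxybenzyl)oxy]methyl}-6,6-dimethylcyclohexane-1-carboxylate | O[C@H]1CCC(C)(C)[C@@H](C(=O)OCc2ccccc2)[C@@]1(CO)COCc3ccc(OC)cc3 | intermediate
14 | benzyl (1R,2R,3S)-2-formyl-3-hydroxy-2-{[(4-methoxybenzyl)oxy]methyl}-6,6-dimethylcyclohexane-1-carboxylate | O[C@H]1CCC(C)(C)[C@@H](C(=O)OCc2ccccc2)[C@@]1(C=O)COCc3ccc(OC)cc3 | intermediate
15 | benzyl (1R,2R,3S)-3-acetoxy-2-formyl-2-{[(4-methoxybenzyl)oxy]methyl}-6,6-dimethylcyclohexane-1-carboxylate | CC(=O)O[C@H]1CCC(C)(C)[C@@H](C(=O)OCc2ccccc2)[C@@]1(C=O)COCc3ccc(OC)cc3 | intermediate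
16 | benzyl (1R,2R,3S)-3-acetoxy-2-formyl-2-(hydroxymethyl)-6,6-dimethylcyclohexane-1-carboxylate (ring A hydroxy aldehyde) | CC(=O)O[C@H]1CCC(C)(C)[C@@H](C(=O)OCc2ccccc2)[C@@]1(C=O)CO | intermediate
17 | 2,2,6-trimethyl-4H-1,3-dioxin-4-one | CC1=CC(=O)OC(C)(C)O1 | starting material
18 | benzyl (1R,2R,3S)-3-acetoxy-2-formyl-6,6-dimethyl-2-{[(3-oxobutanoyl)oxy]methyl}cyclohexane-1-carboxylate (acetoacetate) | CC(=O)O[C@H]1CCC(C)(C)[C@@H](C(=O)OCc2ccccc2)[C@@]1(C=O)COC(=O)CC(C)=O | intermediate
19 | benzyl (6S,7R,11S)-11-acetoxy-4-acetyl-8,8-dimethyl-3-oxo-2-oxaspiro[5.5]undec-4-ene-7-carboxylate (spiro lactone dienophile, C8=C9) | CC(=O)O[C@H]1CCC(C)(C)[C@@H](C(=O)OCc3ccccc3)[C@@]12COC(=O)C(C(C)=O)=C2 | intermediate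
20 | buta-1,3-diene | C=CC=C | starting material
21 | Diels–Alder adduct: ring A (C1 OAc, C5 CO2Bn) spiro at C10 to the δ-lactone, cis-fused to ring C (C12=C13), acetyl on C8; 1S,5R,8S,9S,10S in target numbering | CC(=O)O[C@H]1CCC(C)(C)[C@@H](C(=O)OCc3ccccc3)[C@@]12COC(=O)[C@@]1(C(C)=O)CC=CC[C@H]12 | intermediate
22 | trifluoroacetyl diketone: as 21 with C8–C(=O)CH2C(=O)CF3 | CC(=O)O[C@H]1CCC(C)(C)[C@@H](C(=O)OCc3ccccc3)[C@@]12COC(=O)[C@@]1(C(=O)CC(=O)C(F)(F)F)CC=CC[C@H]12 | intermediate
23 | diazoketone: as 21 with C8–C(=O)CH=N2 (key-step precursor) | CC(=O)O[C@H]1CCC(C)(C)[C@@H](C(=O)OCc3ccccc3)[C@@]12COC(=O)[C@@]1(C(=O)C=[N+]=[N-])CC=CC[C@H]12 | intermediate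
24 | cyclopropyl ketone: C16 bonded to C12, C13 and C15, cyclopropane on the ring C face that carried the acyl arm (key-step product) | CC(=O)O[C@H]1CCC(C)(C)[C@@H](C(=O)OCc5ccccc5)[C@@]12COC(=O)[C@@]13C[C@H]4[C@@H](C[C@H]12)[C@H]4C3=O | intermediate
25 | bicyclo[3.2.1]octanone: benzyl ester of the 17-nor target skeleton (C15 ketone, C16H2); 1S,5R,8S,9S,10S,13R | CC(=O)O[C@H]1CCC(C)(C)[C@@H](C(=O)OCc4ccccc4)[C@@]12COC(=O)[C@@]13C[C@@H](CC[C@H]12)CC3=O | intermediate
26 | bis(dimethylamino)methane | CN(C)CN(C)C | starting material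
27 | Mannich base: 25 with an exo CH2NMe2 group on C16 (C16 configuration of no consequence) | CC(=O)O[C@H]1CCC(C)(C)[C@@H](C(=O)OCc4ccccc4)[C@@]12COC(=O)[C@@]13C[C@@H](CC[C@H]12)[C@H](CN(C)C)C3=O | intermediate
28 | 16-methylene ketone: benzyl ester with C16=C17H2 conjugated to the C15 ketone | CC(=O)O[C@H]1CCC(C)(C)[C@@H](C(=O)OCc4ccccc4)[C@@]12COC(=O)[C@@]13C[C@@H](CC[C@H]12)C(=C)C3=O | intermediate
29 | CNP0161834.1, (1S,5R,8S,9S,10S,13R,16R) in the numbering above | CC(=O)O[C@H]1CCC(C)(C)[C@@H](C(=O)O)[C@@]12COC(=O)[C@@]13C[C@@H](CC[C@H]12)[C@@H](C)C3=O | target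

**Step count**
Total: 18 steps. Longest linear sequence: 18 steps (1 → 29); compounds 3, 8, 10, 17, 20 and 26 are purchased.

**Steps most likely to fail**

Step 13 (Diels–Alder). The diene may not discriminate well enough between the two faces of C9, or the hindered dienophile may react so slowly that butadiene oligomerises first. The fallback moves from substrate control to catalyst control. Starting from 19, the cycloaddition would be run with a chelating chiral Lewis acid, [Cu((S,S)-t-Bu-box)](SbF6)2 or its enantiomer (a divalent copper bis(oxazoline) complex). It binds both carbonyl groups of the 2-acyl enoate and shields one face; the ligand enantiomer that reinforces attack on the C1 face would be used. The route is rejoined at 21, and no new compound is made (F0).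

Step 2 (Rh-catalysed vinylation). The β-carbons of 2 are flanked by the quaternary C4, so insertion may be slow, hydrolysis of the vinylborate may outrun addition, and a second addition to 4 may erode the yield. The fallback uses iminium catalysis. Starting from 2, nitromethane would be added with a 9-amino-9-deoxy-epi-cinchona primary amine salt (under high pressure if needed) to give (5S)-4,4-dimethyl-5-(nitromethyl)cyclohex-2-en-1-one F1. An oxidative Nef-type conversion (NaNO2, AcOH, DMSO, 35 °C) would then turn the nitromethyl group into the carboxylic acid, rejoining the route at 6.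

Step 15 (key cyclopropanation). The carbenoid may be diverted into insertion at the allylic C11–H bond or into an ylide with the lactone carbonyl, or the conformer with the acyl arm axial may be too sparsely populated. The fallback closes the same C16–C13 bond by a radical path. Starting from 23, HBr (48% aq., Et2O, 0 °C) would give the C8 bromoacetyl lactone (bromomethyl ketone) F2. Slow addition of Bu3SnH with AIBN (benzene, 80 °C) would then let the α-keto radical at C16 cyclise 5-exo onto C13, with hydrogen transfer to C12, rejoining the route at 25.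

**Further compounds**
F0 | step 13 | none | none
F1 | step 2 | (5S)-4,4-dimethyl-5-(nitromethyl)cyclohex-2-en-1-one | O=C1C=CC(C)(C)[C@@H](C[N+](=O)[O-])C1
F2 | step 15 | bromomethyl ketone: as 21 with C8–C(=O)CH2Br | CC(=O)O[C@H]1CCC(C)(C)[C@@H](C(=O)OCc3ccccc3)[C@@]12COC(=O)[C@@]1(C(=O)CBr)CC=CC[C@H]12
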